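## Retrosynthetic overview

1. Target ⇐ hydroxy acid (last: oxidation of the allylic alcohol to the enal; before it: acidolysis of a 4-methoxybenzyl ester) ⇐ Mitsunobu esterification, with inversion at C7, of a bicyclic alcohol with (2E,4E,6R)-4,6-dimethylocta-2,4-dienoic acid (stereocentre from asymmetric hydrogenation of tiglic acid).
2. C4 carboxyl stereocentre ⇐ alcoholysis and decarboxylation of a spiro Meldrum's acid, the ester enol being protonated anti to the C3a methyl group.
3. Key disconnection: the C3a–C4 bond (ring B) together with the C3a–C3 bond (ring A). The spiro hydrindenone ⇐ a monocyclic 2-furylcarbinol by a dearomative carbon-Piancatelli cascade; ring B (six-membered) closes first, ring A (cyclopentenone) second, in the same flask.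
4. Enabling feature: ring A is a 4,4,5-trisubstituted cyclopent-2-enone, the retron of a Piancatelli rearrangement. C2(=O)–C1=C7a–C3a(CH3) is a 2-methylfuran in disguise (furan O = ketone O), and C3a is the methyl-bearing α-carbon of its furfuryl cation, within reach of a C4 nucleophile tethered through C7–C6–C5 to the neighbouring furan β-carbon (C7a).
5. Furan precursor ⇐ 2-methylfuran-3-carbonyl chloride: C7 is set by asymmetric transfer hydrogenation (the only stereocentre set by catalysis for the core; C3a, C3 and C4 are relayed from it), then Vilsmeier formylation, Barbier allylation and reductive alkylation of Meldrum's acid.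

Key step: step 10

Remark: locants follow 2H-indene numbering (C2 ketone, C1=C7a alkene, C3 side chain, C3a methyl, C4 carboxyl, C7 acyloxy); the stereocentre of the acyl chain is read from the SMILES as 6R, so the dienoic acid is built in the (R)-series.

## Route

Step 1
Reactants: 1 2-methylfuran-3-carbonyl chloride
Product: 2 ethyl 3-(2-methylfuran-3-yl)-3-oxopropanoate
Conditions: KO2CCH2CO2Et, MgCl2, Et3N, MeCN, 0 °C → rt; then aq. HCl
Reagents that add atoms: potassium ethyl malonate, CCOC(=O)CC(=O)[O-].[K+]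
Why: C-acylation of the magnesium enolate of the malonate half ester by the acid chloride and loss of CO2 (decarboxylative Claisen-type acylation) should give the β-keto ester without touching the furan.

Step 2
Reactants: 2 ethyl 3-(2-methylfuran-3-yl)-3-oxopropanoate
Product: 3 ethyl (3R)-3-hydroxy-3-(2-methylfuran-3-yl)propanoate
Conditions: RuCl[(R,R)-TsDPEN](p-cymene) (1 mol %), HCO2H/Et3N (5:2), rt
Reagents that add atoms: none
Why: Noyori–Ikariya asymmetric transfer hydrogenation, in which the furyl group plays the aryl role, should set the carbinol stereocentre (the future C7) under catalyst control; the (R,R)-catalyst is chosen to give the 3R alcohol, and the mild conditions spare the acid-sensitive furylcarbinol.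

Step 3
Reactants: 3 ethyl (3R)-3-hydroxy-3-(2-methylfuran-3-yl)propanoate
Product: 4 ethyl (3R)-3-[(tert-butyldiphenylsilyl)oxy]-3-(2-methylfuran-3-yl)propanoate
Conditions: TBDPSCl, imidazole, DMF, rt
Reagents that add atoms: tert-butyl(chloro)diphenylsilane, CC(C)(C)[Si](Cl)(c1ccccc1)c1ccccc1
Why: Silylation gives a bulky, acid-robust ether that is a poor leaving group, so that this furyl-substituted carbinol carbon does not ionise in step 10.

Step 4
Reactants: 4 ethyl (3R)-3-[(tert-butyldiphenylsilyl)oxy]-3-(2-methylfuran-3-yl)propanoate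
Product: 5 ethyl (3R)-3-[(tert-butyldiphenylsilyl)oxy]-3-(5-formyl-2-methylfuran-3-yl)propanoate
Conditions: POCl3, DMF, 0 °C → rt; then aq. NaOAc
Reagents that add atoms: N,N-dimethylformamide, CN(C)C=O; water, O
Why: Vilsmeier–Haack formylation should occur at the only free α-position of the electron-rich 2,3-dialkylfuran.

Step 5
Reactants: 6 2-methylidenepropane-1,3-diol
Product: 7 2-({[tert-butyl(dimethyl)silyl]oxy}methyl)prop-2-en-1-ol
Conditions: NaH (1 equiv), THF, 0 °C; then TBSCl
Reagents that add atoms: tert-butyl(chloro)dimethylsilane, CC(C)(C)[Si](C)(C)Cl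
Why: Monosilylation of a symmetrical diol through its sparingly soluble mono-alkoxide is a standard desymmetrising protection.

Step 6
Reactants: 7 2-({[tert-butyl(dimethyl)silyl]oxy}methyl)prop-2-en-1-ol
Product: 8 {[2-(bromomethyl)prop-2-en-1-yl]oxy}(tert-butyl)dimethylsilane
Conditions: CBr4, PPh3, CH2Cl2, 0 °C
Reagents that add atoms: tetrabromomethane, BrC(Br)(Br)Br
Why: The Appel reaction converts the primary allylic alcohol into the bromide under neutral conditions that leave the silyl ether intact.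

Step 7
Reactants: 5 ethyl (3R)-3-[(tert-butyldiphenylsilyl)oxy]-3-(5-formyl-2-methylfuran-3-yl)propanoate; 8 {[2-(bromomethyl)prop-2-en-1-yl]oxy}(tert-butyl)dimethylsilane
Product: 9 ethyl (3R)-3-[(tert-butyldiphenylsilyl)oxy]-3-{5-[3-({[tert-butyl(dimethyl)silyl]oxy}methyl)-1-hydroxybut-3-en-1-yl]-2-methylfuran-3-yl}propanoate (both carbinol epimers)
Conditions: Zn, THF/sat. aq. NH4Cl, rt
Reagents that add atoms: none
Why: The aqueous Barbier allylation is chemoselective for the aldehyde over the ester; the new carbinol centre needs no control because it is ionised in step 10.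

Step 8
Reactants: 9 ethyl (3R)-3-[(tert-butyldiphenylsilyl)oxy]-3-{5-[3-({[tert-butyl(dimethyl)silyl]oxy}methyl)-1-hydroxybut-3-en-1-yl]-2-methylfuran-3-yl}propanoate
Product: 10 (3R)-3-[(tert-butyldiphenylsilyl)oxy]-3-{5-[3-({[tert-butyl(dimethyl)silyl]oxy}methyl)-1-hydroxybut-3-en-1-yl]-2-methylfuran-3-yl}propanal (both carbinol epimers)
Conditions: i-Bu2AlH (2.2 equiv), CH2Cl2, −78 °C; then aq. potassium sodium tartrate
Reagents that add atoms: none
Why: Partial reduction of the β-silyloxy ester should stop at the aldehyde because the chelated aluminium hemiacetal persists at −78 °C (one equivalent of hydride is consumed by the free hydroxyl).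

Step 9
Reactants: 10 (3R)-3-[(tert-butyldiphenylsilyl)oxy]-3-{5-[3-({[tert-butyl(dimethyl)silyl]oxy}methyl)-1-hydroxybut-3-en-1-yl]-2-methylfuran-3-yl}propanal
Product: 12 5-[(3R)-3-[(tert-butyldiphenylsilyl)oxy]-3-{5-[3-({[tert-butyl(dimethyl)silyl]oxy}methyl)-1-hydroxybut-3-en-1-yl]-2-methylfuran-3-yl}propyl]-2,2-dimethyl-1,3-dioxane-4,6-dione (both carbinol epimers), via alkylidene Meldrum's acid 11 (not isolated)
Conditions: Meldrum's acid, Hantzsch ester, L-proline (20 mol %), EtOH, rt
Reagents that add atoms: Meldrum's acid (2,2-dimethyl-1,3-dioxane-4,6-dione), CC1(C)OC(=O)CC(=O)O1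
Why: Knoevenagel condensation followed in the same flask by conjugate hydride transfer from the Hantzsch ester (organocatalytic reductive alkylation) gives the mono-alkylated Meldrum's acid; the fast condensation should outrun β-elimination of the silyloxy group.

Step 10
Reactants: 12 5-[(3R)-3-[(tert-butyldiphenylsilyl)oxy]-3-{5-[3-({[tert-butyl(dimethyl)silyl]oxy}methyl)-1-hydroxybut-3-en-1-yl]-2-methylfuran-3-yl}propyl]-2,2-dimethyl-1,3-dioxane-4,6-dione
Product: 14 (3'R,3a'R,7'R)-7'-[(tert-butyldiphenylsilyl)oxy]-3'-[2-({[tert-butyl(dimethyl)silyl]oxy}methyl)prop-2-en-1-yl]-2,2,3a'-trimethyl-3',3a',6',7'-tetrahydro-2'H-spiro[[1,3]dioxane-5,4'-indene]-2',4,6(5'H)-trione (spiro hydrindenone), via spiro-dihydrobenzofuran adduct 13 (not isolated)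
Conditions: Dy(OTf)3 (10 mol %), 4 Å MS, MeCN (0.01 M), 80 °C
Reagents that add atoms: none
Why: Proposed new method: Dy(OTf)3 ionises the 2-furylcarbinol to the furfuryl (2-alkylidene-2H-furanium) cation, whose methyl-bearing ring carbon is attacked by the enol carbon of the tethered Meldrum's acid to give the dearomatised adduct 13; Lewis-acid ionisation of the tertiary allylic C–O bond of 13 then gives a 2-oxidopentadienyl cation that closes to the cyclopentenone, while the competing C–C ionisation only returns the furfuryl cation. The closest known reactions are the Piancatelli and aza-Piancatelli rearrangements (the same furanium capture and 4π closure with O- and N-nucleophiles, also at a substituted furan carbon), the Lewis-acid SN1 alkylation of 1,3-dicarbonyl compounds by furfuryl and benzylic alcohols, and the Lewis-acid 1,3-O-to-C shift of allyl vinyl ethers; new is the carbon nucleophile in the first role. Ring B closes 6-exo-trig onto the C=O+ carbon (the C3a–C4 bond), ring A by conrotatory 4π electrocyclisation (the C3a–C3 bond, overall a 1,3-O-to-C shift in which the furan oxygen becomes the ketone oxygen). C3a is controlled by C7: in the half-chair of the cyclohexenyl cation the bulky silyloxy group should stay pseudoequatorial, which fixes the ring pucker and so the sense of conrotation, the methyl group turning to the face anti to the silyloxy group; C3 follows from conrotation of the E-configured enol terminus and is also the expected thermodynamic epimer (side chain cis to methyl, trans to the spiro carbon). The step needs site selectivity for the ring carbon over the carbinol carbon, secured by the three-atom tether (which cannot reach the exocyclic carbon) and by high dilution, and chemoselective ionisation, secured because only the free 2-furylcarbinol and not the silyl ether at C7 is activated, with molecular sieves keeping water out of the competing oxa-Piancatelli path.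

Step 11
Reactants: 14 spiro hydrindenone
Product: 16 4-methoxybenzyl (3R,3aS,4R,7R)-7-[(tert-butyldiphenylsilyl)oxy]-3-[2-({[tert-butyl(dimethyl)silyl]oxy}methyl)prop-2-en-1-yl]-3a-methyl-2-oxo-3,3a,4,5,6,7-hexahydro-2H-indene-4-carboxylate, via malonic half ester 15 (not isolated)
Conditions: 4-MeOC6H4CH2OH, DMAP, pyridine, 100 °C
Reagents that add atoms: 4-methoxybenzyl alcohol, COc1ccc(CO)cc1
Why: Alcoholysis of the Meldrum's acid releases acetone and gives a malonic half ester that decarboxylates in hot pyridine; the ester enol should be protonated on the exo (axial) face anti to the axial C3a methyl group, which places the ester equatorial and cis to the methyl group (4R).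

Step 12
Reactants: 16 4-methoxybenzyl (3R,3aS,4R,7R)-7-[(tert-butyldiphenylsilyl)oxy]-3-[2-({[tert-butyl(dimethyl)silyl]oxy}methyl)prop-2-en-1-yl]-3a-methyl-2-oxo-3,3a,4,5,6,7-hexahydro-2H-indene-4-carboxylate
Product: 17 4-methoxybenzyl (3R,3aS,4R,7R)-7-hydroxy-3-[2-(hydroxymethyl)prop-2-en-1-yl]-3a-methyl-2-oxo-3,3a,4,5,6,7-hexahydro-2H-indene-4-carboxylate
Conditions: HF·pyridine, pyridine/THF, 0 °C → rt
Reagents that add atoms: none
Why: Buffered fluoride removes both silyl ethers without base, so the enone, the C3 centre and the 4-methoxybenzyl ester are left alone.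

Step 13
Reactants: 17 4-methoxybenzyl (3R,3aS,4R,7R)-7-hydroxy-3-[2-(hydroxymethyl)prop-2-en-1-yl]-3a-methyl-2-oxo-3,3a,4,5,6,7-hexahydro-2H-indene-4-carboxylate
Product: 18 4-methoxybenzyl (3R,3aS,4R,7R)-3-[2-({[tert-butyl(dimethyl)silyl]oxy}methyl)prop-2-en-1-yl]-7-hydroxy-3a-methyl-2-oxo-3,3a,4,5,6,7-hexahydro-2H-indene-4-carboxylate
Conditions: TBSCl (1.05 equiv), imidazole, CH2Cl2, −20 → 0 °C
Reagents that add atoms: tert-butyl(chloro)dimethylsilane, CC(C)(C)[Si](C)(C)Cl
Why: The primary allylic hydroxyl is silylated much faster than the secondary ring hydroxyl, which leaves C7–OH free for esterification.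

Step 14
Reactants: 19 (2E)-2-methylbut-2-enoic acid (tiglic acid)
Product: 20 (2R)-2-methylbutanoic acid
Conditions: Ru(OAc)2[(R)-H8-BINAP] (0.5 mol %), H2 (4 atm), MeOH, rt
Reagents that add atoms: none
Why: Asymmetric hydrogenation of the carboxylate-bound trisubstituted alkene by the ruthenium dicarboxylate–diphosphine catalyst sets the chain stereocentre; the ligand antipode is chosen to give the 2R acid.

Step 15
Reactants: 20 (2R)-2-methylbutanoic acid
Product: 21 (2R)-2-methylbutan-1-ol
Conditions: LiAlH4, Et2O, 0 °C → rt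
Reagents that add atoms: none
Why: Hydride reduction of the acid to the primary alcohol does not touch the α-stereocentre.

Step 16
Reactants: 21 (2R)-2-methylbutan-1-ol
Product: 23 (2E,4R)-2,4-dimethylhex-2-enal, via (2R)-2-methylbutanal 22 (not isolated)
Conditions: TEMPO (cat.), PhI(OAc)2, CH2Cl2, rt; then Ph3P=C(Me)CHO, 40 °C
Reagents that add atoms: 2-(triphenylphosphoranylidene)propanal, CC(C=O)=P(c1ccccc1)(c1ccccc1)c1ccccc1
Why: Oxoammonium oxidation gives the volatile, epimerisable aldehyde under nearly neutral conditions, and it is trapped in the same flask by a Wittig reaction with the stabilised ylide, which should give the E-trisubstituted enal.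

Step 17
Reactants: 23 (2E,4R)-2,4-dimethylhex-2-enal
Product: 24 ethyl (2E,4E,6R)-4,6-dimethylocta-2,4-dienoate
Conditions: (EtO)2P(O)CH2CO2Et, NaH, THF, 0 °C → rt
Reagents that add atoms: triethyl phosphonoacetate, CCOC(=O)CP(=O)(OCC)OCC
Why: The Horner–Wadsworth–Emmons olefination of an enal is reliably E-selective and completes the dienoate.

Step 18
Reactants: 24 ethyl (2E,4E,6R)-4,6-dimethylocta-2,4-dienoate
Product: 25 (2E,4E,6R)-4,6-dimethylocta-2,4-dienoic acid
Conditions: LiOH, THF/MeOH/H2O, rt; then aq. HCl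
Reagents that add atoms: lithium hydroxide, [Li+].[OH-]
Why: Saponification frees the acid; the remote stereocentre is not enolisable.

Step 19
Reactants: 18 4-methoxybenzyl (3R,3aS,4R,7R)-3-[2-({[tert-butyl(dimethyl)silyl]oxy}methyl)prop-2-en-1-yl]-7-hydroxy-3a-methyl-2-oxo-3,3a,4,5,6,7-hexahydro-2H-indene-4-carboxylate; 25 (2E,4E,6R)-4,6-dimethylocta-2,4-dienoic acid
Product: 26 4-methoxybenzyl (3R,3aS,4R,7S)-3-[2-({[tert-butyl(dimethyl)silyl]oxy}methyl)prop-2-en-1-yl]-7-{[(2E,4E,6R)-4,6-dimethylocta-2,4-dienoyl]oxy}-3a-methyl-2-oxo-3,3a,4,5,6,7-hexahydro-2H-indene-4-carboxylate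
Conditions: PPh3, DIAD, toluene, 0 °C → rt
Reagents that add atoms: none
Why: The Mitsunobu reaction should displace the activated equatorial allylic hydroxyl by the carboxylate with SN2 inversion, giving the axial 7S ester cis to the angular methyl group, as is well established for γ-hydroxy enones.

Step 20
Reactants: 26 4-methoxybenzyl (3R,3aS,4R,7S)-3-[2-({[tert-butyl(dimethyl)silyl]oxy}methyl)prop-2-en-1-yl]-7-{[(2E,4E,6R)-4,6-dimethylocta-2,4-dienoyl]oxy}-3a-methyl-2-oxo-3,3a,4,5,6,7-hexahydro-2H-indene-4-carboxylate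
Product: 27 (3R,3aS,4R,7S)-7-{[(2E,4E,6R)-4,6-dimethylocta-2,4-dienoyl]oxy}-3-[2-(hydroxymethyl)prop-2-en-1-yl]-3a-methyl-2-oxo-3,3a,4,5,6,7-hexahydro-2H-indene-4-carboxylic acid
Conditions: TFA/CH2Cl2/H2O, anisole, 0 °C → rt
Reagents that add atoms: none
Why: Acidolysis cleaves the 4-methoxybenzyl ester (the benzyl cation is trapped by anisole) and the primary silyl ether in one operation, and the electron-poor allylic dienoate at C7 should not ionise.

Step 21
Reactants: 27 (3R,3aS,4R,7S)-7-{[(2E,4E,6R)-4,6-dimethylocta-2,4-dienoyl]oxy}-3-[2-(hydroxymethyl)prop-2-en-1-yl]-3a-methyl-2-oxo-3,3a,4,5,6,7-hexahydro-2H-indene-4-carboxylic acid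
Product: 28 (3R,3aS,4R,7S)-7-{[(2E,4E,6R)-4,6-dimethylocta-2,4-dienoyl]oxy}-3-(2-formylprop-2-en-1-yl)-3a-methyl-2-oxo-3,3a,4,5,6,7-hexahydro-2H-indene-4-carboxylic acid (CNP0302671.3)
Conditions: TEMPO (10 mol %), PhI(OAc)2, CH2Cl2, rt
Reagents that add atoms: none
Why: The oxoammonium oxidation is selective for the primary allylic alcohol, tolerates the free carboxylic acid and, without water, should stop at the 2-substituted acrolein.

## Compound list

1 | 2-methylfuran-3-carbonyl chloride | Cc1occc1C(=O)Cl | starting material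
2 | ethyl 3-(2-methylfuran-3-yl)-3-oxopropanoate | CCOC(=O)CC(=O)c1ccoc1C | intermediate
3 | ethyl (3R)-3-hydroxy-3-(2-methylfuran-3-yl)propanoate | CCOC(=O)C[C@@H](O)c1ccoc1C | intermediate
4 | ethyl (3R)-3-[(tert-butyldiphenylsilyl)oxy]-3-(2-methylfuran-3-yl)propanoate | CCOC(=O)C[C@@H](O[Si](c1ccccc1)(c1ccccc1)C(C)(C)C)c1ccoc1C | intermediate
5 | ethyl (3R)-3-[(tert-butyldiphenylsilyl)oxy]-3-(5-formyl-2-methylfuran-3-yl)propanoate | CCOC(=O)C[C@@H](O[Si](c1ccccc1)(c1ccccc1)C(C)(C)C)c1cc(C=O)oc1C | intermediate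
6 | 2-methylidenepropane-1,3-diol | C=C(CO)CO | starting material
7 | 2-({[tert-butyl(dimethyl)silyl]oxy}methyl)prop-2-en-1-ol | C=C(CO)CO[Si](C)(C)C(C)(C)C | intermediate
8 | {[2-(bromomethyl)prop-2-en-1-yl]oxy}(tert-butyl)dimethylsilane | C=C(CBr)CO[Si](C)(C)C(C)(C)C | intermediate
9 | ethyl (3R)-3-[(tert-butyldiphenylsilyl)oxy]-3-{5-[3-({[tert-butyl(dimethyl)silyl]oxy}methyl)-1-hydroxybut-3-en-1-yl]-2-methylfuran-3-yl}propanoate (both carbinol epimers) | CCOC(=O)C[C@@H](O[Si](c1ccccc1)(c1ccccc1)C(C)(C)C)c1cc(C(O)CC(=C)CO[Si](C)(C)C(C)(C)C)oc1C | intermediate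
10 | (3R)-3-[(tert-butyldiphenylsilyl)oxy]-3-{5-[3-({[tert-butyl(dimethyl)silyl]oxy}methyl)-1-hydroxybut-3-en-1-yl]-2-methylfuran-3-yl}propanal (both carbinol epimers) | O=CC[C@@H](O[Si](c1ccccc1)(c1ccccc1)C(C)(C)C)c1cc(C(O)CC(=C)CO[Si](C)(C)C(C)(C)C)oc1C | intermediate
11 | 5-[(3R)-3-[(tert-butyldiphenylsilyl)oxy]-3-{5-[3-({[tert-butyl(dimethyl)silyl]oxy}methyl)-1-hydroxybut-3-en-1-yl]-2-methylfuran-3-yl}propylidene]-2,2-dimethyl-1,3-dioxane-4,6-dione | CC1(C)OC(=O)C(=CC[C@@H](O[Si](c2ccccc2)(c2ccccc2)C(C)(C)C)c2cc(C(O)CC(=C)CO[Si](C)(C)C(C)(C)C)oc2C)C(=O)O1 | intermediate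
12 | 5-[(3R)-3-[(tert-butyldiphenylsilyl)oxy]-3-{5-[3-({[tert-butyl(dimethyl)silyl]oxy}methyl)-1-hydroxybut-3-en-1-yl]-2-methylfuran-3-yl}propyl]-2,2-dimethyl-1,3-dioxane-4,6-dione (both carbinol epimers) | CC1(C)OC(=O)C(CC[C@@H](O[Si](c2ccccc2)(c2ccccc2)C(C)(C)C)c2cc(C(O)CC(=C)CO[Si](C)(C)C(C)(C)C)oc2C)C(=O)O1 | intermediate
13 | (4'R)-4'-[(tert-butyldiphenylsilyl)oxy]-2'-[3-({[tert-butyl(dimethyl)silyl]oxy}methyl)but-3-en-1-ylidene]-2,2,7a'-trimethyl-4',5',6',7a'-tetrahydro-2'H-spiro[[1,3]dioxane-5,7'-[1]benzofuran]-4,6-dione (dearomatised adduct; either configuration at C7a' and either alkene geometry, all converge) | C=C(CO[Si](C)(C)C(C)(C)C)CC=C1C=C2[C@H](O[Si](c3ccccc3)(c3ccccc3)C(C)(C)C)CCC3(C(=O)OC(C)(C)OC3=O)C2(C)O1 | intermediate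
14 | (3'R,3a'R,7'R)-7'-[(tert-butyldiphenylsilyl)oxy]-3'-[2-({[tert-butyl(dimethyl)silyl]oxy}methyl)prop-2-en-1-yl]-2,2,3a'-trimethyl-3',3a',6',7'-tetrahydro-2'H-spiro[[1,3]dioxane-5,4'-indene]-2',4,6(5'H)-trione (methyl trans to silyloxy, cis to the C3' side chain) | C=C(CO[Si](C)(C)C(C)(C)C)C[C@H]1C(=O)C=C2[C@H](O[Si](c3ccccc3)(c3ccccc3)C(C)(C)C)CCC3(C(=O)OC(C)(C)OC3=O)[C@@]21C | intermediate
15 | (3R,3aR,7R)-7-[(tert-butyldiphenylsilyl)oxy]-3-[2-({[tert-butyl(dimethyl)silyl]oxy}methyl)prop-2-en-1-yl]-4-{[(4-methoxyphenyl)methoxy]carbonyl}-3a-methyl-2-oxo-3,3a,4,5,6,7-hexahydro-2H-indene-4-carboxylic acid (both C4 epimers) | C=C(CO[Si](C)(C)C(C)(C)C)C[C@H]1C(=O)C=C2[C@H](O[Si](c3ccccc3)(c3ccccc3)C(C)(C)C)CCC(C(=O)O)(C(=O)OCc3ccc(OC)cc3)[C@@]21C | intermediate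
16 | 4-methoxybenzyl (3R,3aS,4R,7R)-7-[(tert-butyldiphenylsilyl)oxy]-3-[2-({[tert-butyl(dimethyl)silyl]oxy}methyl)prop-2-en-1-yl]-3a-methyl-2-oxo-3,3a,4,5,6,7-hexahydro-2H-indene-4-carboxylate | C=C(CO[Si](C)(C)C(C)(C)C)C[C@H]1C(=O)C=C2[C@H](O[Si](c3ccccc3)(c3ccccc3)C(C)(C)C)CC[C@@H](C(=O)OCc3ccc(OC)cc3)[C@@]21C | intermediate
17 | 4-methoxybenzyl (3R,3aS,4R,7R)-7-hydroxy-3-[2-(hydroxymethyl)prop-2-en-1-yl]-3a-methyl-2-oxo-3,3a,4,5,6,7-hexahydro-2H-indene-4-carboxylate | C=C(CO)C[C@H]1C(=O)C=C2[C@H](O)CC[C@@H](C(=O)OCc3ccc(OC)cc3)[C@@]21C | intermediate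
18 | 4-methoxybenzyl (3R,3aS,4R,7R)-3-[2-({[tert-butyl(dimethyl)silyl]oxy}methyl)prop-2-en-1-yl]-7-hydroxy-3a-methyl-2-oxo-3,3a,4,5,6,7-hexahydro-2H-indene-4-carboxylate | C=C(CO[Si](C)(C)C(C)(C)C)C[C@H]1C(=O)C=C2[C@H](O)CC[C@@H](C(=O)OCc3ccc(OC)cc3)[C@@]21C | intermediate
19 | (2E)-2-methylbut-2-enoic acid (tiglic acid) | C/C=C(\C)C(=O)O | starting material
20 | (2R)-2-methylbutanoic acid | CC[C@@H](C)C(=O)O | intermediate
21 | (2R)-2-methylbutan-1-ol | CC[C@@H](C)CO | intermediate
22 | (2R)-2-methylbutanal | CC[C@@H](C)C=O | intermediate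
23 | (2E,4R)-2,4-dimethylhex-2-enal | CC[C@@H](C)/C=C(\C)C=O | intermediate
24 | ethyl (2E,4E,6R)-4,6-dimethylocta-2,4-dienoate | CCOC(=O)/C=C/C(C)=C/[C@H](C)CC | intermediate
25 | (2E,4E,6R)-4,6-dimethylocta-2,4-dienoic acid | OC(=O)/C=C/C(C)=C/[C@H](C)CC | intermediate
26 | 4-methoxybenzyl (3R,3aS,4R,7S)-3-[2-({[tert-butyl(dimethyl)silyl]oxy}methyl)prop-2-en-1-yl]-7-{[(2E,4E,6R)-4,6-dimethylocta-2,4-dienoyl]oxy}-3a-methyl-2-oxo-3,3a,4,5,6,7-hexahydro-2H-indene-4-carboxylate | C=C(CO[Si](C)(C)C(C)(C)C)C[C@H]1C(=O)C=C2[C@@H](OC(=O)/C=C/C(C)=C/[C@H](C)CC)CC[C@@H](C(=O)OCc3ccc(OC)cc3)[C@@]21C | intermediate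
27 | (3R,3aS,4R,7S)-7-{[(2E,4E,6R)-4,6-dimethylocta-2,4-dienoyl]oxy}-3-[2-(hydroxymethyl)prop-2-en-1-yl]-3a-methyl-2-oxo-3,3a,4,5,6,7-hexahydro-2H-indene-4-carboxylic acid | C=C(CO)C[C@H]1C(=O)C=C2[C@@H](OC(=O)/C=C/C(C)=C/[C@H](C)CC)CC[C@@H](C(=O)O)[C@@]21C | intermediate
28 | (3R,3aS,4R,7S)-7-{[(2E,4E,6R)-4,6-dimethylocta-2,4-dienoyl]oxy}-3-(2-formylprop-2-en-1-yl)-3a-methyl-2-oxo-3,3a,4,5,6,7-hexahydro-2H-indene-4-carboxylic acid | C=C(C=O)C[C@H]1C(=O)C=C2[C@@H](OC(=O)/C=C/C(C)=C/[C@H](C)CC)CC[C@@H](C(=O)O)[C@@]21C | target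

## Step count and risks

Total step count: 21. Longest linear sequence: 14 steps (steps 1–4, 7–13 and 19–21).

**Step 10 (proposed new method).** The Meldrum's acid adduct 13 may revert to the furfuryl cation faster than its C–O bond ionises, so that the cation is drained by intermolecular alkylation at the carbinol carbon or, with traces of water, by the oxa-Piancatelli path. The sense of conrotation may also be poorly controlled, which would erode the configuration at C3a. The fallback sets out from 12 and uses known chemistry only. A classical Piancatelli rearrangement of 12 with water (ZnCl2, acetone/H2O, 60 °C) should give the trans-4-hydroxy-4-methylcyclopent-2-enone F1. DBU in MeCN at 50 °C should then eliminate water by E1cB to the transient cyclopentadienone F2, as in the known base-mediated isomerisation of 4-hydroxycyclopentenones. F2 is captured by 6-exo Michael addition of the Meldrum's acid anion at the methyl-bearing β-carbon. Because this addition is reversible, the fused enone with the equatorial silyloxy group should accumulate under thermodynamic control (a spiro adduct at the other β-carbon can revert), and acidification returns to the route at 14.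

**Step 19.** The carboxylate must enter syn to the axial C3a methyl group, so E2 elimination to the cross-conjugated dienone or incomplete inversion may compete with substitution.

**Step 11.** Facial selectivity in the C-protonation of the ester enol may be poor, giving the C4 epimer. The fallback sets out from 15, isolated by running the alcoholysis at 80 °C and stopping before decarboxylation. Coupling with 1-hydroxypyridine-2(1H)-thione (DCC, DMAP, CH2Cl2, dark) should give the Barton ester F3. Irradiation with visible light in the presence of t-BuSH (benzene, rt) should then decarboxylate it by a radical chain, the C4 radical taking hydrogen from the thiol on the exo face anti to the methyl group, and returns to the route at 16.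

## Further compounds

F1 | step 10 | 5-[(3R)-3-[(tert-butyldiphenylsilyl)oxy]-3-{4-[2-({[tert-butyl(dimethyl)silyl]oxy}methyl)prop-2-en-1-yl]-5-hydroxy-5-methyl-3-oxocyclopent-1-en-1-yl}propyl]-2,2-dimethyl-1,3-dioxane-4,6-dione (hydroxyl trans to the allyl group, both ring diastereomers) | C=C(CO[Si](C)(C)C(C)(C)C)CC1C(=O)C=C([C@H](O[Si](c2ccccc2)(c2ccccc2)C(C)(C)C)CCC2C(=O)OC(C)(C)OC2=O)C1(C)O
F2 | step 10 | 5-[(3R)-3-[(tert-butyldiphenylsilyl)oxy]-3-{4-[2-({[tert-butyl(dimethyl)silyl]oxy}methyl)prop-2-en-1-yl]-5-methyl-3-oxocyclopenta-1,4-dien-1-yl}propyl]-2,2-dimethyl-1,3-dioxane-4,6-dione (transient cyclopentadienone) | C=C(CO[Si](C)(C)C(C)(C)C)CC1=C(C)C([C@H](O[Si](c2ccccc2)(c2ccccc2)C(C)(C)C)CCC2C(=O)OC(C)(C)OC2=O)=CC1=O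
F3 | step 11 | 4-(4-methoxybenzyl) 4-(2-thioxopyridin-1(2H)-yl) (3R,3aR,7R)-7-[(tert-butyldiphenylsilyl)oxy]-3-[2-({[tert-butyl(dimethyl)silyl]oxy}methyl)prop-2-en-1-yl]-3a-methyl-2-oxo-3,3a,6,7-tetrahydro-2H-indene-4,4(5H)-dicarboxylate (both C4 epimers) | C=C(CO[Si](C)(C)C(C)(C)C)C[C@H]1C(=O)C=C2[C@H](O[Si](c3ccccc3)(c3ccccc3)C(C)(C)C)CCC(C(=O)OCc3ccc(OC)cc3)(C(=O)On3ccccc3=S)[C@@]21C
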